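**The price.** 2.62 is the number to watch here: the nucleophile price, the nucleophile gone from its free form per electrophile turned, as I read it from the maple run.

| setting | maple | alder | eta | theta | epsilon |
|---|---|---|---|---|---|
| electrophile | 33 mM | 33 mM | 33 mM | 33 mM | 33 mM |
| nucleophile | 83 mM | 140 mM | 66.0 mM | 86.0 mM | 110 mM |
| gas | 6.6 mM (held) | 6.6 mM (held) | 6.6 mM (held) | 6.6 mM (held) | 6.6 mM (held) |
| remark | run made earlier | run made earlier |  |  |  |
| time |  |  | 12 min | 12 min | 12 min |

| run | time / min | electrophile / % | target / % |
|---|---|---|---|
| maple | 0.500 | 63 | 42 |
| maple | 1.00 | 44 | 60 |
| maple | 2.50 | 25 | 75 |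
| maple | 6.00 | 14 | 86 |
| alder | 0.500 | 42 | 56 |
| alder | 1.00 | 25 | 75 |
| alder | 2.50 | 11 | 92 |
| alder | 6.00 | 0 | 99 |

(each reading ± 1.5 percentage points)

- at the start none of the gas is in solution

- part of the electrophile that has reacted at the end, eta
- part of the electrophile that has reacted at the end, theta
- part of the electrophile that has reacted at the end, epsilon
- what raising the concentration of nucleophile from its lowest to its highest value here does to the part of the electrophile that has reacted (changes below 5 percentage points count as none) (it falls / it rises / no change)

**Reading it.** I treat the loss of electrophile as a pseudo-first-order rate that follows free nucleophile. Over its first 0.500 min, the alder run loses electrophile at 1.74 min⁻¹, and I replace its nucleophile curve by the charge. Between 2.50 min and 6.00 min, the maple run loses electrophile at 0.166 min⁻¹. So I estimate that maple then holds 16.1 % of its nucleophile charge free, with 80.5 % of its electrophile turned on the mean, and that gives the price.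

**The error.** The charge overstates alder's mean nucleophile. Charging the price brings that mean to 82.1 % of the charge, and the price moves to 2.71, so the shortcut costs little.

**Turning nucleophile.** By hand, the charge divided by the price and by the electrophile charge gives the reach, the part of the electrophile that the nucleophile can pay for. That is 76.3 % for eta, where nucleophile is the limiting reagent, 99.4 % for theta and 127 % for epsilon, which is above full. The runs agree in direction: at 6.00 min, maple keeps 14 % of its electrophile and alder 0 %.

**Turning time.** Maple's target gains just 11 percentage points between 2.50 min and 6.00 min, so I expect the 12 min to bring each flask towards its reach. I commit to eta near its reach, theta a little under it, epsilon nearly full, and a rise across the range.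

**The result.** The forecast gives 86 %, 93 % and 97 %, with eta above my figure, and says it rises, on the ground that “k falls with time, not with conversion”. The flasks give 81.6 %, 92.9 % and 97.9 %: it rises, by 16 points.

    nucleophile + acid set free ⇌ protonated nucleophile, settled at all times (K = 1.40 × 10⁵ M⁻¹)
    2 nucleophile → self-condensation product (k = 0.0400 M⁻¹ s⁻¹)
    acid set free + free base ⇌ salt of the base (K = 170 M⁻¹, k = 2.10 M⁻¹ s⁻¹)
    electrophile + nucleophile → acid set free + target (k = 0.280 M⁻¹ s⁻¹)
    gas ⇌ free base, rate k5*(csat - [free base]) (kL = 0.190 s⁻¹)

**Why eta lags.** At 12 min, eta holds 1.62 % of its nucleophile free, so it has paid 2.41 per electrophile, below my price. Its lower nucleophile charge is the main reason eta stands at 81.6 % against epsilon's 97.9 %. Part of that is the running short of nucleophile, with parking as protonated nucleophile and self-condensation acting together: without the first, eta gives 97.2 %, and without the second, 93.1 %.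

**A second flask.** With 28 mM of nucleophile, otherwise as epsilon, the price gives a reach of 32.4 %. That flask gives 41.0 %, above the reach, with 0.59 % of its nucleophile free and a price of 2.05.

The earlier runs and the new flask come from a simulation for substances that don't exist; scatter was added.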